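The runs stem from a simulated flask for an exercise.

A small charge of initiator, 100 µM against 20 mM of free monomer, was what I had to judge: could this flask stand until 20 h, or did I have to stop it earlier?

| flask | free monomer | initiator | remark | time |
|---|---|---|---|---|
| dawn | 20 mM | 67 µM | run made earlier |  |
| dusk | 20 mM | 150 µM | run made earlier |  |
| summer | 30 mM | 100 µM | run made earlier |  |
| flask | 20 mM | 100 µM |  | 20 h |

- dawn (time / h: monomer in chains / %): 0.667: 54.2; 1.33: 82.0; 2.00: 92.7; 4.00: 98.5; 6.00: 98.8; 12.0: 98.4; 20.0: 97.0
- dusk (time / h: monomer in chains / %): 0.667: 77.8; 1.33: 91.1; 2.00: 90.9; 4.00: 82.3; 6.00: 77.6; 12.0: 58.8; 20.0: 42.5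
- summer (time / h: monomer in chains / %): 0.667: 71.5; 1.50: 93.8; 4.00: 98.0; 8.00: 98.7; 20.0: 96.5

(each reading ± 0.5 percentage points)

- the analysis behind the earlier runs scatters by 0.5 percentage points, standard deviation

- time, not beyond 20 h, at which the flask holds most monomer in chains
- the amount of monomer in chains, in percent of the free monomer charged, at that time
- earliest time at which at least nineteen twentieths of that best amount are there
- latest time at which they still are

1. Late in the earlier runs the chains were falling, so I read a first-order loss constant from the readings at 6.00 h and 20.0 h for dawn and dusk, and at 8.00 h and 20.0 h for summer: dawn 0.00131 h⁻¹, summer 0.00188 h⁻¹, dusk 0.0430 h⁻¹. Dawn's fall was 1.8 percentage points against a scatter of 0.5 points, so its constant is rough.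

2. Dawn and summer differed in [initiator], yet their ratios r = [free monomer]/[initiator] were 299 and 300, and their losses were of one size. Dusk had r = 133. So I worked in logarithms of r.

3. My loss slope, the fall in log10 of the loss constant per unit rise in log10 r, came to 4.33.

4. The flask, at r = 200, lies 0.496 of the way from dawn to dusk on that scale. That gave me 0.00743 h⁻¹, or 13.8% of the chains lost over 20 h. I decided to stop the flask early.

5. The forecast gave a peak of 97.4% at 3.1 h, with the window from 1.6 h to 9.7 h, and it took 0.008 per hour for the loss. Of its ratio rule it said: “This interpolation is the weak point”.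

6. The flask gave 96.0% at 2.74 h, with the window from 1.42 h to 9.75 h.

    free monomer + initiator → living end + monomer in chains (k = 6.82 M⁻¹ min⁻¹)
    free monomer + living end → monomer in chains + living end, rate k2*[living end]*[free monomer] (k = 365 M⁻¹ min⁻¹)
    initiator + monomer in chains → initiator + over-reaction product (k = 145 M⁻¹ min⁻¹)

7. From 10.0 h to 20 h the flask lost chains at 0.00784 h⁻¹, beside my 0.00743 h⁻¹. This pseudo-first-order loss ran on the initiator still there, 0.901% of its own charge, which with the hidden constant makes 0.00784 h⁻¹. The shrinking supply of initiator was the largest single effect on the highest amount in the flask: the same run without that shrinking reached 68.5% instead of 96.0%. With 12 mM of free monomer the best was 89.3%, below the forecast's low end; a result like that would have made it wrong.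

8. With 50 mM of free monomer, r is 500, beyond the readings, and the slope gives 1.41 × 10⁻⁴ h⁻¹, or 0.281% lost over 20 h. That neighbour ended with 0.349% as over-reaction product and 99.7% in chains.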